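The target is (−)-syringaresinol (furofuran core, two syringyl rings) whose O-4 atoms carry erythro guaiacylglycerol units. Unit C sits on one side. Unit B, extended through its guaiacyl O-4 by unit A, sits on the other. The route rests on cutting C7–C8 of unit B. It exploits that C7 hangs on an electron-rich guaiacyl ring (a non-enolisable aldehyde) and C8 on syringyl O-4 (a glycolate CH2 once C9 is an N-acyloxazolidinone). One MgCl2-catalysed anti-aldol joins the core–unit C aryloxyacetyl imide to the unit A-bearing benzaldehyde, sets C7 and C8 together under auxiliary control and silylates O-7. A single reduction then unveils all three units.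

Key step: step 8

Numbering remark: in each C3 unit, C7 is the benzylic carbinol carbon, C8 the aryloxy-bearing carbon and C9 the terminal carbon. Unit A (outer) is 7R,8S, unit B (middle) is 7S,8R, unit C (lone) is 7S,8R, and the core is 7R,7'R,8S,8'S.
Assumption: (−)-syringaresinol is bought as the isolated lignan and brings in the four furofuran stereocentres.
Assumption: α-aryloxyacetyl imides follow the facial sense of N-propionyl imides in the MgCl2-catalysed anti-aldol (attack on the chelated Z-enolate opposite the benzyl group), so the (S)-auxiliary serves unit A and the (R)-auxiliary serves units B and C.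

Step 1
Reactants: 1 (S)-4-benzyl-1,3-oxazolidin-2-one; 2 bromoacetyl bromide
Product: 4 (S)-4-benzyl-3-(bromoacetyl)-1,3-oxazolidin-2-one, via lithium amide 3 (not isolated)
Conditions: n-BuLi, THF, −78 °C; then 2, −78 to 0 °C
Reagents that add atoms: none
Why: N-acylation of a lithiated oxazolidinone (standard preparation of an Evans imide), in which the acyl bromide reacts far faster than the alkyl bromide and the C4 stereocentre is not involved.

Step 2
Reactants: 4 (S)-4-benzyl-3-(bromoacetyl)-1,3-oxazolidin-2-one; 5 (E)-isoeugenol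
Product: 6 (S)-4-benzyl-3-{[2-methoxy-4-((E)-prop-1-enyl)phenoxy]acetyl}-1,3-oxazolidin-2-one
Conditions: K2CO3, dry acetone, rt
Reagents that add atoms: none
Why: Williamson ether synthesis, in which the guaiacyl phenoxide displaces the carbonyl-activated primary bromide by SN2 much faster than it attacks an imide carbonyl, and no stereocentre is formed.

Step 3
Reactants: 6 (S)-4-benzyl-3-{[2-methoxy-4-((E)-prop-1-enyl)phenoxy]acetyl}-1,3-oxazolidin-2-one; 7 vanillin acetate (4-formyl-2-methoxyphenyl acetate)
Product: 8 unit A anti-aldol adduct: (S)-4-benzyl-3-[(2R,3R)-3-(4-acetoxy-3-methoxyphenyl)-2-{2-methoxy-4-[(E)-prop-1-enyl]phenoxy}-3-(trimethylsilyloxy)propanoyl]-1,3-oxazolidin-2-one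
Conditions: MgCl2 (0.2 equiv), Et3N, TMSCl, EtOAc, 23 °C; filtration through Et3N-deactivated silica (no acidic desilylation)
Reagents that add atoms: chlorotrimethylsilane, C[Si](C)(C)Cl
Why: Magnesium-halide-catalysed anti-aldol reaction of an N-acyloxazolidinone with a non-enolisable aromatic aldehyde (Evans anti-aldol), in which the (S)-benzyl group shields one face of the chelated magnesium Z-enolate and so sets C8, the boat-like transition state places C7–O anti to C8–O (erythro), and TMSCl traps the aldolate as its silyl ether; the step is also the small-scale rehearsal of step 8.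

Step 4
Reactants: 8 unit A anti-aldol adduct
Product: 10 aldehyde fragment: (S)-4-benzyl-3-[(2R,3R)-3-(4-acetoxy-3-methoxyphenyl)-2-(4-formyl-2-methoxyphenoxy)-3-(trimethylsilyloxy)propanoyl]-1,3-oxazolidin-2-one, via ozonide 9 (not isolated)
Conditions: O3, CH2Cl2, −78 °C (Sudan Red 7B end point); then PPh3, −78 °C to rt
Reagents that add atoms: ozone, [O-][O+]=O
Why: Ozonolysis with reductive work-up, in which the conjugated propenyl double bond adds ozone far faster than the arenes and the neutral, water-free medium spares the TMS ether, the aryl acetate and the imide, so that no stereocentre is touched.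

Step 5
Reactants: 11 (R)-4-benzyl-1,3-oxazolidin-2-one; 2 bromoacetyl bromide
Product: 13 (R)-4-benzyl-3-(bromoacetyl)-1,3-oxazolidin-2-one, via lithium amide 12 (not isolated)
Conditions: n-BuLi, THF, −78 °C; then 2, −78 to 0 °C
Reagents that add atoms: none
Why: N-acylation of a lithiated oxazolidinone as in step 1, in the enantiomeric series, with the stereocentre not involved.

Step 6
Reactants: 13 (R)-4-benzyl-3-(bromoacetyl)-1,3-oxazolidin-2-one (2.2 equiv); 14 (−)-syringaresinol
Product: 15 bis-imide: (−)-syringaresinol 4,4'-bis-O-{2-[(R)-4-benzyl-2-oxo-1,3-oxazolidin-3-yl]-2-oxoethyl} ether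
Conditions: K2CO3, dry acetone/DMF, rt
Reagents that add atoms: none
Why: Twofold Williamson ether synthesis on the C2-symmetric bisphenol, in which both syringyl phenoxides are alkylated by the activated bromide, the base-stable furofuran keeps its four stereocentres, and no selectivity between the two ends is needed.

Step 7
Reactants: 15 bis-imide; 7 vanillin acetate (0.5 equiv)
Product: 16 imide fragment: 15 in which one arm has become the (2S,3S)-2-aryloxy-3-(4-acetoxy-3-methoxyphenyl)-3-(trimethylsilyloxy)propanoyl imide (unit C) while the other arm is still the OCH2C(O)N imide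
Conditions: MgCl2 (0.2 equiv), Et3N, TMSCl, EtOAc/CH2Cl2, 23 °C; chromatography on Et3N-deactivated silica; recovered 15 recycled
Reagents that add atoms: chlorotrimethylsilane, C[Si](C)(C)Cl
Why: The same magnesium-halide-catalysed anti-aldol reaction, now with the (R)-auxiliary, which sets C8 (chelated Z-enolate, face opposite the benzyl group) and C7 (anti, boat-like transition state) of unit C in the mirror-image sense of step 3; the two homotopic imide arms are told apart only by the deficit of aldehyde, so unreacted 15 is recovered and recycled.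

Step 8
Reactants: 16 imide fragment; 10 aldehyde fragment (1.1 equiv)
Product: 17 coupled tris-imide: units A, B and C on the core, each with C9 as N-acyl-4-benzyloxazolidinone and O-7 as TMS ether (unit A 2R,3R with the S-auxiliary; units B and C 2S,3S with the R-auxiliary), both guaiacyl phenols as acetates
Conditions: MgCl2 (0.3 equiv), Et3N, TMSCl, EtOAc/CH2Cl2, 23 °C; chromatography on Et3N-deactivated silica
Reagents that add atoms: chlorotrimethylsilane, C[Si](C)(C)Cl
Why: MgCl2 and Et3N soft-enolise the only CH2 imide of 16 to the chelated magnesium Z-enolate, which adds reversibly to the aldehyde of 10, and TMSCl silylates the magnesium aldolate, which frees the catalyst and makes the C7–C8 bond formation irreversible. The closest known reaction type is the magnesium-halide-catalysed anti-aldol of N-acyloxazolidinones (Evans anti-aldol), which works best with non-enolisable, electron-rich aromatic aldehydes such as this 4-alkoxy-3-methoxybenzaldehyde. No ring is closed. C8 of unit B is set by the (R)-benzyl group, which shields one face of the chelated enolate as in alkylations of such imides, and C7 is set relative to C8 by the boat-like transition state that leads from the Z-enolate to the anti (erythro) adduct, while the other eight stereocentres lie too far from the reacting atoms to interfere. The step needs chemoselectivity among three imides, and this is secured because the imides of units A and C carry only a tertiary α-C–H held in the imide plane by A(1,3) strain, are capped as TMS ethers against retro-aldol, and are of the very product type that survives these conditions, while 10 holds the only aldehyde. The weak Lewis acid and amine base leave the acid-labile furofuran, the aryl acetates and the silyl ethers untouched.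

Step 9
Reactants: 17 coupled tris-imide
Product: 19 target CNP0316493.2, via tris-TMS ether 18 (not isolated)
Conditions: LiBH4 (excess), MeOH (additive), THF, 0 °C to rt; aq. NH4Cl; then K2CO3 (cat.), MeOH, 0 °C to rt, argon; reversed-phase chromatography
Reagents that add atoms: none
Why: Reductive cleavage of N-acyloxazolidinones with LiBH4 (hydride attack at the exocyclic carbonyl) turns all three C9 acyl groups into CH2OH and at the same time reduces off both aryl acetates, and base-catalysed methanolysis then removes the three TMS ethers; C8 is never enolised and no C7–O bond is broken, so all ten stereocentres are kept.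

Compound list
1 | (S)-4-benzyl-1,3-oxazolidin-2-one | O=C1N[C@@H](Cc2ccccc2)CO1 | starting material
2 | bromoacetyl bromide | O=C(Br)CBr | starting material
3 | N-lithio-(S)-4-benzyl-1,3-oxazolidin-2-one | [Li]N1[C@@H](Cc2ccccc2)COC1=O | intermediate
4 | (S)-4-benzyl-3-(bromoacetyl)-1,3-oxazolidin-2-one | O=C(CBr)N1[C@@H](Cc2ccccc2)COC1=O | intermediate
5 | (E)-isoeugenol | C/C=C/c1ccc(O)c(OC)c1 | starting material
6 | (S)-4-benzyl-3-{[2-methoxy-4-((E)-prop-1-enyl)phenoxy]acetyl}-1,3-oxazolidin-2-one | C/C=C/c1ccc(OCC(=O)N2[C@@H](Cc3ccccc3)COC2=O)c(OC)c1 | intermediate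
7 | vanillin acetate (4-formyl-2-methoxyphenyl acetate) | CC(=O)Oc1ccc(C=O)cc1OC | starting material
8 | unit A anti-aldol adduct (2R,3R; S-auxiliary; O-7 TMS; propenyl on ring B) | COc1cc([C@@H](O[Si](C)(C)C)[C@H](C(=O)N2[C@@H](Cc3ccccc3)COC2=O)Oc2ccc(/C=C/C)cc2OC)ccc1OC(C)=O | intermediate
9 | secondary ozonide of 8 (1,2,4-trioxolane, mixture at the two ring carbons) | COc1cc([C@@H](O[Si](C)(C)C)[C@H](C(=O)N2[C@@H](Cc3ccccc3)COC2=O)Oc2ccc(C3OC(C)OO3)cc2OC)ccc1OC(C)=O | intermediate
10 | aldehyde fragment (unit A adduct with 4-formyl-2-methoxyphenoxy group) | COc1cc([C@@H](O[Si](C)(C)C)[C@H](C(=O)N2[C@@H](Cc3ccccc3)COC2=O)Oc2ccc(C=O)cc2OC)ccc1OC(C)=O | intermediate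
11 | (R)-4-benzyl-1,3-oxazolidin-2-one | O=C1N[C@H](Cc2ccccc2)CO1 | starting material
12 | N-lithio-(R)-4-benzyl-1,3-oxazolidin-2-one | [Li]N1[C@H](Cc2ccccc2)COC1=O | intermediate
13 | (R)-4-benzyl-3-(bromoacetyl)-1,3-oxazolidin-2-one | O=C(CBr)N1[C@H](Cc2ccccc2)COC1=O | intermediate
14 | (−)-syringaresinol (7R,7'R,8S,8'S) | COc1cc([C@@H]2OC[C@@H]3[C@H]2CO[C@H]3c2cc(OC)c(O)c(OC)c2)cc(OC)c1O | starting material
15 | bis-imide of (−)-syringaresinol (two R-auxiliaries) | COc1cc([C@@H]2OC[C@@H]3[C@H]2CO[C@H]3c2cc(OC)c(OCC(=O)N3[C@H](Cc4ccccc4)COC3=O)c(OC)c2)cc(OC)c1OCC(=O)N1[C@H](Cc2ccccc2)COC1=O | intermediate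
16 | imide fragment (core, unit C as 2S,3S TMS-capped aldol imide, second arm free CH2 imide) | COc1cc([C@@H]2OC[C@@H]3[C@H]2CO[C@H]3c2cc(OC)c(O[C@H](C(=O)N3[C@H](Cc4ccccc4)COC3=O)[C@@H](O[Si](C)(C)C)c3ccc(OC(C)=O)c(OC)c3)c(OC)c2)cc(OC)c1OCC(=O)N1[C@H](Cc2ccccc2)COC1=O | intermediate
17 | coupled tris-imide tris-TMS ether diacetate | COc1cc([C@@H](O[Si](C)(C)C)[C@H](C(=O)N2[C@@H](Cc3ccccc3)COC2=O)Oc2ccc([C@H](O[Si](C)(C)C)[C@@H](C(=O)N3[C@H](Cc4ccccc4)COC3=O)Oc3c(OC)cc([C@@H]4OC[C@@H]5[C@H]4CO[C@H]5c4cc(OC)c(O[C@H](C(=O)N5[C@H](Cc6ccccc6)COC5=O)[C@@H](O[Si](C)(C)C)c5ccc(OC(C)=O)c(OC)c5)c(OC)c4)cc3OC)cc2OC)ccc1OC(C)=O | intermediate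
18 | 7-O-tris(trimethylsilyl) ether of the target | COc1cc([C@@H](O[Si](C)(C)C)[C@H](CO)Oc2ccc([C@H](O[Si](C)(C)C)[C@@H](CO)Oc3c(OC)cc([C@@H]4OC[C@@H]5[C@H]4CO[C@H]5c4cc(OC)c(O[C@H](CO)[C@@H](O[Si](C)(C)C)c5ccc(O)c(OC)c5)c(OC)c4)cc3OC)cc2OC)ccc1O | intermediate
19 | CNP0316493.2 | COc1cc([C@@H](O)[C@H](CO)Oc2ccc([C@H](O)[C@@H](CO)Oc3c(OC)cc([C@@H]4OC[C@@H]5[C@H]4CO[C@H]5c4cc(OC)c(O[C@H](CO)[C@@H](O)c5ccc(O)c(OC)c5)c(OC)c4)cc3OC)cc2OC)ccc1O | target

Total step count: 9. Longest linear sequence: 6 steps (1, 2, 3, 4, 8, 9).

Steps most likely to fail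

Step 8. The many chelating imide and dimethoxyaryl sites of two large fragments may sequester the magnesium catalyst and slow turnover. The anti selectivity may also erode if the α-aryloxy oxygen and its ortho-methoxy groups compete for magnesium. The fallback sets out from 16 and 10 and comes back at 17. Compound 16 is enolised stoichiometrically with Bu2BOTf/i-Pr2NEt (CH2Cl2, −78 to 0 °C) to the dibutylboron Z-enolate F1. This is added at −78 °C to 10 precomplexed with Et2AlCl. Because the aldehyde is activated outside the boron chelate, this Lewis-acid-mediated variant of the Evans aldol reaction runs through an open transition state on the same enolate face. After a non-oxidative aqueous work-up it should give the anti β-hydroxy imide F2. TMSCl/imidazole (CH2Cl2, 0 °C) then gives 17.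

Step 7. Over-addition on the second arm may occur. TMS ethers may also be lost during the demanding separation of three species of similar polarity, and this would cut the throughput of the precious core. The fallback sets out from 14 and 13 and comes back at 16. It moves the desymmetrisation to the phenol stage.
- Compound 14 is alkylated with one equivalent of 13 (K2CO3, acetone) to the mono-imide phenol F3. This differs from 14 and 15 in its number of free phenols and should separate easily.
- With only one donor arm left, the MgCl2/Et3N/TMSCl anti-aldol can be driven with an excess of 7 and extra TMSCl to the doubly silylated adduct F4.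
- Brief stirring with aqueous NaHCO3/THF hydrolyses only the aryl silyl ether to the phenol adduct F5.
- A second Williamson alkylation with 13 (K2CO3, acetone) gives 16.

Step 9. Hydride may attack the ring carbonyl of the crowded imides, opening the auxiliary instead of releasing it, at any of the three sites. Retro-aldol cleavage may also set in once a silyl ether is lost in the basic medium. The fallback sets out from 17 and comes back at 19. LiOH/H2O2 (THF/H2O, 0 °C; Na2SO3 quench; acidification to about pH 4) attacks the exocyclic carbonyl selectively even in hindered imides. It also removes the acetates and the TMS ethers, to give the triacid F6. BH3·THF (excess, THF, 0 °C to rt) reduces the three carboxylic acids chemoselectively to the C9 alcohols of 19.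

Further compounds
F1 | step 8 | dibutylboron Z-enolate of 16 | CCCCB(CCCC)O/C(=C\Oc1c(OC)cc([C@@H]2OC[C@@H]3[C@H]2CO[C@H]3c2cc(OC)c(O[C@H](C(=O)N3[C@H](Cc4ccccc4)COC3=O)[C@@H](O[Si](C)(C)C)c3ccc(OC(C)=O)c(OC)c3)c(OC)c2)cc1OC)N1[C@H](Cc2ccccc2)COC1=O
F2 | step 8 | anti β-hydroxy imide (17 with free C7–OH in unit B) | COc1cc([C@@H](O[Si](C)(C)C)[C@H](C(=O)N2[C@@H](Cc3ccccc3)COC2=O)Oc2ccc([C@H](O)[C@@H](C(=O)N3[C@H](Cc4ccccc4)COC3=O)Oc3c(OC)cc([C@@H]4OC[C@@H]5[C@H]4CO[C@H]5c4cc(OC)c(O[C@H](C(=O)N5[C@H](Cc6ccccc6)COC5=O)[C@@H](O[Si](C)(C)C)c5ccc(OC(C)=O)c(OC)c5)c(OC)c4)cc3OC)cc2OC)ccc1OC(C)=O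
F3 | step 7 | mono-imide phenol of (−)-syringaresinol | COc1cc([C@@H]2OC[C@@H]3[C@H]2CO[C@H]3c2cc(OC)c(OCC(=O)N3[C@H](Cc4ccccc4)COC3=O)c(OC)c2)cc(OC)c1O
F4 | step 7 | doubly silylated adduct (unit C installed, syringyl phenol as TMS ether) | COc1cc([C@@H]2OC[C@@H]3[C@H]2CO[C@H]3c2cc(OC)c(O[C@H](C(=O)N3[C@H](Cc4ccccc4)COC3=O)[C@@H](O[Si](C)(C)C)c3ccc(OC(C)=O)c(OC)c3)c(OC)c2)cc(OC)c1O[Si](C)(C)C
F5 | step 7 | phenol adduct (unit C installed, syringyl phenol free) | COc1cc([C@@H]2OC[C@@H]3[C@H]2CO[C@H]3c2cc(OC)c(O[C@H](C(=O)N3[C@H](Cc4ccccc4)COC3=O)[C@@H](O[Si](C)(C)C)c3ccc(OC(C)=O)c(OC)c3)c(OC)c2)cc(OC)c1O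
F6 | step 9 | triacid (target with the three C9 carbons as CO2H) | COc1cc([C@@H](O)[C@H](C(=O)O)Oc2ccc([C@H](O)[C@@H](C(=O)O)Oc3c(OC)cc([C@@H]4OC[C@@H]5[C@H]4CO[C@H]5c4cc(OC)c(O[C@H](C(=O)O)[C@@H](O)c5ccc(O)c(OC)c5)c(OC)c4)cc3OC)cc2OC)ccc1O
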